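**Plan**
1. Retrosynthesis: cut C12–C13 (Suzuki–Miyaura) and C11=C12 (chromium olefination) to release the butenolide. Then cut the ring-fusion bond C5–C10 together with C7–C8, which opens both rings to one chain. Then cut C9–C8 (Sonogashira), C10–C20 and C9–I (ynoate carbocupration), C4–C18 and C4–C5 (enolate alkylations), and C1–C2 (dianion alkylation).
2. Enabling feature: ring B consists of two three-carbon units, C5–C6–C7 and C8–C9–C10, joined at both ends. A temporary ketone at C6 makes C5 and then C7 nucleophilic. The C11 ester on C9 makes C10 electrophilic and, once the ethynyl group C8≡C17 has shifted to an allene, C8 as well, so the exocyclic C8=C17 methylene is what remains of the alkyne.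
3. Forward order: the acyclic chain first, then ring A (C5–C10) and ring B (C7–C8) in one base-mediated cascade, then removal of the C6 oxygen, and the dienyl butenolide last.
4. Stereochemistry: C3 is set by catalytic asymmetric hydrogenation and C4 by chelate-controlled double alkylation relayed from C3. C10, C5 and C9 are all set in the cascade by substrate control.
5. Helpers: the C6 ketone (removed as its tosylhydrazone), the tert-butyl ester at C19 (later reduced and acetylated), the TBS ether at O3, and the alkynyl TMS group.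

Key step: step 11

Remark: labdane numbering is used throughout (decalin C1–C10, C11/C12 in the side chain, C17 the exocyclic methylene carbon, C18 the methyl and C19 the oxygenated carbon on C4, C20 the methyl on C10); α is the face of C20. The enoate geometry in 11, 13, 14 and 15 is an E/Z mixture and has no consequence, because C9 and C10 become sp3 in step 11.

**Route**

Step 1
Reactants: 1 tert-butyl acetoacetate; 2 3-bromo-1-(trimethylsilyl)prop-1-yne
Product: 3 tert-butyl 3-oxo-7-(trimethylsilyl)hept-6-ynoate
Conditions: NaH, THF, 0 °C; n-BuLi, 0 °C; then 2, 0 °C → rt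
Reagents that add atoms: none
Why: γ-Alkylation of the acetoacetate dianion, whose terminal enolate carbon is the more nucleophilic site, by the propargylic bromide should give the β-keto ester that already holds C19, C4, C3, C2, C1, C10 and C9.

Step 2
Reactants: 3 tert-butyl 3-oxo-7-(trimethylsilyl)hept-6-ynoate
Product: 4 tert-butyl (3R)-3-hydroxy-7-(trimethylsilyl)hept-6-ynoate
Conditions: H2 (4 atm), RuCl2[(R)-BINAP] (0.5 mol%), MeOH, 40 °C
Reagents that add atoms: none
Why: Noyori asymmetric hydrogenation of a β-keto ester, in which the (R)-BINAP ligand directs hydrogen to one face of the ester-chelated ketone and so sets C3 as R, while the silyl-capped alkyne should be reduced far more slowly at this pressure.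

Step 3
Reactants: 4 tert-butyl (3R)-3-hydroxy-7-(trimethylsilyl)hept-6-ynoate; 5 allyl bromide
Product: 6 tert-butyl (2R,3R)-3-hydroxy-2-(prop-2-en-1-yl)-7-(trimethylsilyl)hept-6-ynoate (anti)
Conditions: LDA (2.2 equiv), THF, −78 → −20 °C; 5, DMPU, −78 → −20 °C
Reagents that add atoms: none
Why: Fráter–Seebach alkylation, in which the chelated lithium alkoxide–enolate dianion is alkylated on the face away from the C3 side chain and should therefore give the anti product.

Step 4
Reactants: 6 tert-butyl (2R,3R)-3-hydroxy-2-(prop-2-en-1-yl)-7-(trimethylsilyl)hept-6-ynoate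
Product: 7 tert-butyl (2S,3R)-3-hydroxy-2-methyl-2-(prop-2-en-1-yl)-7-(trimethylsilyl)hept-6-ynoate
Conditions: LDA (2.5 equiv), THF, −78 → −10 °C; MeI, DMPU, −78 → 0 °C
Reagents that add atoms: iodomethane (CI)
Why: Second Fráter–Seebach alkylation, in which the re-formed chelated dianion takes up the electrophile on the same face as before, so that methyl ends anti and allyl syn to the hydroxyl and the quaternary C4 is set by relay from C3.

Step 5
Reactants: 7 tert-butyl (2S,3R)-3-hydroxy-2-methyl-2-(prop-2-en-1-yl)-7-(trimethylsilyl)hept-6-ynoate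
Product: 8 tert-butyl (2S,3R)-3-[(tert-butyldimethylsilyl)oxy]-2-methyl-2-(prop-2-en-1-yl)-7-(trimethylsilyl)hept-6-ynoate
Conditions: TBSOTf, 2,6-lutidine, CH2Cl2, 0 °C → rt
Reagents that add atoms: tert-butyldimethylsilyl trifluoromethanesulfonate (CC(C)(C)[Si](C)(C)OS(=O)(=O)C(F)(F)F)
Why: Silyl ether formation with the silyl triflate protects the hindered carbinol, because a free β-hydroxy ester would undergo retro-aldol cleavage under the alkoxide conditions of step 11.

Step 6
Reactants: 8 tert-butyl (2S,3R)-3-[(tert-butyldimethylsilyl)oxy]-2-methyl-2-(prop-2-en-1-yl)-7-(trimethylsilyl)hept-6-ynoate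
Product: 9 tert-butyl (2S,3R)-3-[(tert-butyldimethylsilyl)oxy]-2-methyl-2-(prop-2-en-1-yl)hept-6-ynoate
Conditions: K2CO3 (0.2 equiv), MeOH, rt
Reagents that add atoms: none
Why: Methanolysis of the alkynyl C–Si bond (protiodesilylation) frees the terminal alkyne and should leave the silyl ether and the tert-butyl ester untouched.

Step 7
Reactants: 9 tert-butyl (2S,3R)-3-[(tert-butyldimethylsilyl)oxy]-2-methyl-2-(prop-2-en-1-yl)hept-6-ynoate
Product: 10 1-tert-butyl 8-methyl (2S,3R)-3-[(tert-butyldimethylsilyl)oxy]-2-methyl-2-(prop-2-en-1-yl)oct-6-ynedioate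
Conditions: n-BuLi, THF, −78 °C; ClCO2Me, −78 → 0 °C
Reagents that add atoms: methyl chloroformate (COC(=O)Cl)
Why: Acylation of the lithium acetylide with a chloroformate gives the ynoate that carries C11, the hindered tert-butyl ester on a quaternary carbon being inert at −78 °C.

Step 8
Reactants: 10 1-tert-butyl 8-methyl (2S,3R)-3-[(tert-butyldimethylsilyl)oxy]-2-methyl-2-(prop-2-en-1-yl)oct-6-ynedioate
Product: 11 1-tert-butyl 8-methyl (2S,3R)-3-[(tert-butyldimethylsilyl)oxy]-7-iodo-2,6-dimethyl-2-(prop-2-en-1-yl)oct-6-enedioate (E/Z mixture)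
Conditions: Me2CuLi, THF, −78 °C; then I2, −78 → 0 °C
Reagents that add atoms: lithium dimethylcuprate ([Li+].C[Cu-]C); iodine (II)
Why: Conjugate addition (carbocupration) of the Gilman reagent to the ynoate places the C20 methyl on C10 and copper on C9, and iodinolysis of the carbon–copper bond should give the α-iodo enoate.

Step 9
Reactants: 11 1-tert-butyl 8-methyl (2S,3R)-3-[(tert-butyldimethylsilyl)oxy]-7-iodo-2,6-dimethyl-2-(prop-2-en-1-yl)oct-6-enedioate; 12 ethynyltrimethylsilane
Product: 13 1-tert-butyl 8-methyl (2S,3R)-3-[(tert-butyldimethylsilyl)oxy]-2,6-dimethyl-2-(prop-2-en-1-yl)-7-[(trimethylsilyl)ethynyl]oct-6-enedioate (E/Z mixture)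
Conditions: Pd(PPh3)2Cl2 (5 mol%), CuI (10 mol%), Et3N, THF, rt
Reagents that add atoms: none
Why: Sonogashira coupling of the electron-poor α-iodo enoate with the terminal alkyne introduces C8 and C17.

Step 10
Reactants: 13 1-tert-butyl 8-methyl (2S,3R)-3-[(tert-butyldimethylsilyl)oxy]-2,6-dimethyl-2-(prop-2-en-1-yl)-7-[(trimethylsilyl)ethynyl]oct-6-enedioate
Product: 14 1-tert-butyl 8-methyl (2S,3R)-3-[(tert-butyldimethylsilyl)oxy]-2,6-dimethyl-2-(2-oxopropyl)-7-[(trimethylsilyl)ethynyl]oct-6-enedioate (E/Z mixture)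
Conditions: PdCl2 (10 mol%), CuCl (1 equiv), O2 (1 atm), DMF/H2O 7:1, rt
Reagents that add atoms: dioxygen (O=O), the net oxygen source (the oxygen atom is delivered through water)
Why: Tsuji–Wacker oxidation of the terminal allyl alkene gives the methyl ketone (C6 with C7) with Markovnikov regiochemistry, the tetrasubstituted enoate and the silyl alkyne being too hindered or too electron-poor to react.

Step 11
Reactants: 14 1-tert-butyl 8-methyl (2S,3R)-3-[(tert-butyldimethylsilyl)oxy]-2,6-dimethyl-2-(2-oxopropyl)-7-[(trimethylsilyl)ethynyl]oct-6-enedioate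
Product: 17 bicyclic keto diester (trans-decalin with 3α-silyloxy 4α-tert-butoxycarbonyl 6-oxo 8-methylidene 9α-methoxycarbonyl 10α-methyl), via ethynyl enoate ketone 15 (not isolated), via monocyclic allenoate 16 (not isolated)
Conditions: KOt-Bu (1.3 equiv), t-BuOH (2 equiv), THF, −20 → 0 °C; then AcOH, −78 °C
Reagents that add atoms: none
Why: Proposed new method: tert-butoxide first cleaves the alkynyl C–Si bond (15) and equilibrates the ketone enolates; the C5 enolate adds to C10 of the 2-ethynyl enoate (Michael addition), the α-ethynyl ester enolate so formed is reprotonated at C17 to the allenoate 16, the C7 enolate then adds to the central allene carbon C8, and the resulting cross-conjugated dienolate is protonated at C7 only at −78 °C, so that C8=C17 stays exocyclic. The closest known reaction type is the α,α′-annulation of a ketone with a 2-(halomethyl)acrylate (Michael addition, regeneration of the acceptor, second Michael addition), together with enolate additions to the sp carbon of 2,3-allenoates and the base-mediated propargyl-to-allenyl shift of 3-alkynoates; what is new is that this shift regenerates the acceptor, so a 2-ethynyl acrylate serves as a three-carbon unit that is electrophilic at both ends. Ring A closes in the 6-exo-trig mode (C5–C10) and ring B in the 6-endo mode at the sp carbon of the allene, with the enolate double bond inside the forming ring (C7–C8). C10 is set in a chair in which the C3 silyl ether is equatorial and the planar C19 ester, not the C18 methyl, is axial, so that the new C10 methyl goes axial beside the ester and the bulky C9 unit goes equatorial, a preference that acts on the adduct as well as on the transition state because the conjugate addition is reversible; C5 is epimerizable through the ketone and should settle in the trans ring fusion, and C9 is protonated reversibly by t-BuOH and should settle with the ester equatorial. The step needs site selectivity between the two enolates and between carbonyl and conjugate attack: only C5 can reach C10 through a six-membered ring (C7 would need an eight-membered one), only C7 can reach C8 once ring A exists, the tert-butyl ester on the quaternary C4 resists Claisen attack, and keeping one equivalent of base until the cold quench holds the product as its dienolate and so prevents drift of the alkene into conjugation.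

Step 12
Reactants: 17 bicyclic keto diester
Product: 18 C6 tosylhydrazone of 17
Conditions: TsNHNH2, MgSO4, THF, rt → 40 °C
Reagents that add atoms: p-toluenesulfonyl hydrazide (Cc1ccc(cc1)S(=O)(=O)NN)
Why: Hydrazone formation (condensation) under neutral dehydrating conditions should derivatize the only ketone from its open β face and keep the exocyclic alkene out of conjugation.

Step 13
Reactants: 18 C6 tosylhydrazone of 17
Product: 19 diol (trans-decalin with 3α-silyloxy, 4α-hydroxymethyl C19, 8-methylidene, 9α-hydroxymethyl C11, C6 as CH2)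
Conditions: LiAlH4 (excess), THF, 0 °C → reflux
Reagents that add atoms: none
Why: Caglioti reduction, in which hydride adds to the tosylhydrazone carbon and loss of sulfinate and N2 leaves C6 as CH2 without moving the non-conjugated alkene, while the same reagent reduces both esters to the primary alcohols.

Step 14
Reactants: 19 diol
Product: 20 hydroxy aldehyde (C11 aldehyde on C9, free C19 alcohol)
Conditions: TEMPO (10 mol%), PhI(OAc)2 (1.1 equiv), CH2Cl2, 0 °C
Reagents that add atoms: none
Why: TEMPO-mediated oxidation through the oxoammonium salt is sterically selective and should oxidize the less hindered C11 alcohol in preference to the neopentyl, axial C19 alcohol that sits beside the silyl ether.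

Step 15
Reactants: 20 hydroxy aldehyde
Product: 21 (E)-alkenyl pinacol boronate (C11=C12–B, free C19 alcohol)
Conditions: CrCl2, LiI, Cl2CHB(pin), THF, rt
Reagents that add atoms: 2-(dichloromethyl)-4,4,5,5-tetramethyl-1,3,2-dioxaborolane (ClC(Cl)B1OC(C)(C)C(C)(C)O1)
Why: Takai–Utimoto olefination with the boron-substituted geminal dichromium reagent should give the E alkenylboronate through anti elimination of the β-oxido adduct, under non-basic conditions that leave the C9 stereocenter and the exocyclic alkene in place.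

Step 16
Reactants: 21 (E)-alkenyl pinacol boronate; 22 3-bromofuran-2(5H)-one
Product: 23 3-O-TBS-14-deoxy-11,12-didehydroandrographolide (free C19 alcohol)
Conditions: Pd(dppf)Cl2 (5 mol%), K3PO4, THF/H2O, 40 °C
Reagents that add atoms: none
Why: Suzuki–Miyaura coupling of the alkenylboronate with the α-bromobutenolide forms C12–C13 with retention of the E geometry.

Step 17
Reactants: 23 3-O-TBS-14-deoxy-11,12-didehydroandrographolide
Product: 24 19-O-acetyl-3-O-TBS-14-deoxy-11,12-didehydroandrographolide
Conditions: Ac2O, pyridine, DMAP (cat.), CH2Cl2, rt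
Reagents that add atoms: acetic anhydride (CC(=O)OC(C)=O)
Why: DMAP-catalysed acylation acetylates the only free hydroxyl, the primary C19 alcohol.

Step 18
Reactants: 24 19-O-acetyl-3-O-TBS-14-deoxy-11,12-didehydroandrographolide
Product: 25 19-O-acetyl-14-deoxy-11,12-didehydroandrographolide (target)
Conditions: HF·pyridine, THF, 0 °C → rt
Reagents that add atoms: none
Why: Fluoride-mediated desilylation under buffered, weakly acidic conditions should free the C3 alcohol without touching the acetate, the diene or the butenolide.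

**Compound list**
1 | tert-butyl acetoacetate | CC(=O)CC(=O)OC(C)(C)C | starting material
2 | 3-bromo-1-(trimethylsilyl)prop-1-yne | C[Si](C)(C)C#CCBr | starting material
3 | tert-butyl 3-oxo-7-(trimethylsilyl)hept-6-ynoate | CC(C)(C)OC(=O)CC(=O)CCC#C[Si](C)(C)C | intermediate
4 | tert-butyl (3R)-3-hydroxy-7-(trimethylsilyl)hept-6-ynoate | CC(C)(C)OC(=O)C[C@H](O)CCC#C[Si](C)(C)C | intermediate
5 | allyl bromide (3-bromoprop-1-ene) | C=CCBr | starting material
6 | tert-butyl (2R,3R)-3-hydroxy-2-(prop-2-en-1-yl)-7-(trimethylsilyl)hept-6-ynoate | C=CC[C@@H](C(=O)OC(C)(C)C)[C@H](O)CCC#C[Si](C)(C)C | intermediate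
7 | tert-butyl (2S,3R)-3-hydroxy-2-methyl-2-(prop-2-en-1-yl)-7-(trimethylsilyl)hept-6-ynoate | C=CC[C@](C)(C(=O)OC(C)(C)C)[C@H](O)CCC#C[Si](C)(C)C | intermediate
8 | tert-butyl (2S,3R)-3-[(tert-butyldimethylsilyl)oxy]-2-methyl-2-(prop-2-en-1-yl)-7-(trimethylsilyl)hept-6-ynoate | C=CC[C@](C)(C(=O)OC(C)(C)C)[C@H](O[Si](C)(C)C(C)(C)C)CCC#C[Si](C)(C)C | intermediate
9 | tert-butyl (2S,3R)-3-[(tert-butyldimethylsilyl)oxy]-2-methyl-2-(prop-2-en-1-yl)hept-6-ynoate | C=CC[C@](C)(C(=O)OC(C)(C)C)[C@H](O[Si](C)(C)C(C)(C)C)CCC#C | intermediate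
10 | 1-tert-butyl 8-methyl (2S,3R)-3-[(tert-butyldimethylsilyl)oxy]-2-methyl-2-(prop-2-en-1-yl)oct-6-ynedioate | C=CC[C@](C)(C(=O)OC(C)(C)C)[C@H](O[Si](C)(C)C(C)(C)C)CCC#CC(=O)OC | intermediate
11 | 1-tert-butyl 8-methyl (2S,3R)-3-[(tert-butyldimethylsilyl)oxy]-7-iodo-2,6-dimethyl-2-(prop-2-en-1-yl)oct-6-enedioate (E/Z mixture) | C=CC[C@](C)(C(=O)OC(C)(C)C)[C@H](O[Si](C)(C)C(C)(C)C)CCC(C)=C(I)C(=O)OC | intermediate
12 | ethynyltrimethylsilane | C#C[Si](C)(C)C | starting material
13 | 1-tert-butyl 8-methyl (2S,3R)-3-[(tert-butyldimethylsilyl)oxy]-2,6-dimethyl-2-(prop-2-en-1-yl)-7-[(trimethylsilyl)ethynyl]oct-6-enedioate (E/Z mixture) | C=CC[C@](C)(C(=O)OC(C)(C)C)[C@H](O[Si](C)(C)C(C)(C)C)CCC(C)=C(C#C[Si](C)(C)C)C(=O)OC | intermediate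
14 | 1-tert-butyl 8-methyl (2S,3R)-3-[(tert-butyldimethylsilyl)oxy]-2,6-dimethyl-2-(2-oxopropyl)-7-[(trimethylsilyl)ethynyl]oct-6-enedioate (E/Z mixture) | CC(=O)C[C@](C)(C(=O)OC(C)(C)C)[C@H](O[Si](C)(C)C(C)(C)C)CCC(C)=C(C#C[Si](C)(C)C)C(=O)OC | intermediate
15 | 1-tert-butyl 8-methyl (2S,3R)-3-[(tert-butyldimethylsilyl)oxy]-7-ethynyl-2,6-dimethyl-2-(2-oxopropyl)oct-6-enedioate (E/Z mixture; not isolated) | CC(=O)C[C@](C)(C(=O)OC(C)(C)C)[C@H](O[Si](C)(C)C(C)(C)C)CCC(C)=C(C#C)C(=O)OC | intermediate
16 | tert-butyl 2-acetyl-6-[(tert-butyldimethylsilyl)oxy]-3-[1-(methoxycarbonyl)propa-1,2-dien-1-yl]-1,3-dimethylcyclohexane-1-carboxylate (ring A only; ester, silyl ether and C10 methyl cis on the α face; acetyl on C5 equatorial and trans to the allenyl group on C10; not isolated) | CC(=O)[C@@H]1[C@](C)(C(=O)OC(C)(C)C)[C@H](O[Si](C)(C)C(C)(C)C)CC[C@@]1(C)C(=C=C)C(=O)OC | intermediate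
17 | bicyclic keto diester: trans-decalin with 3α-OTBS, 4α-CO2t-Bu (C19, axial), 4β-CH3, 5β-H, 6-oxo, 8-methylidene (C17), 9α-CO2CH3 (C11, 9β-H), 10α-CH3 | C=C1CC(=O)[C@@H]2[C@](C)(C(=O)OC(C)(C)C)[C@H](O[Si](C)(C)C(C)(C)C)CC[C@@]2(C)[C@@H]1C(=O)OC | intermediate
18 | C6 tosylhydrazone of 17 | C=C1CC(=NNS(=O)(=O)c2ccc(C)cc2)[C@@H]3[C@](C)(C(=O)OC(C)(C)C)[C@H](O[Si](C)(C)C(C)(C)C)CC[C@@]3(C)[C@@H]1C(=O)OC | intermediate
19 | diol: trans-decalin with 3α-OTBS, 4α-CH2OH (C19), 4β-CH3, 5β-H, 8-methylidene, 9α-CH2OH (C11), 10α-CH3 | C=C1CC[C@@H]2[C@](C)(CO)[C@H](O[Si](C)(C)C(C)(C)C)CC[C@@]2(C)[C@@H]1CO | intermediate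
20 | hydroxy aldehyde: as 19 with 9α-CHO (C11) and free 19-OH | C=C1CC[C@@H]2[C@](C)(CO)[C@H](O[Si](C)(C)C(C)(C)C)CC[C@@]2(C)[C@@H]1C=O | intermediate
21 | (E)-alkenyl pinacol boronate: as 19 with 9α-[(E)-2-(4,4,5,5-tetramethyl-1,3,2-dioxaborolan-2-yl)ethenyl] and free 19-OH | C=C1CC[C@@H]2[C@](C)(CO)[C@H](O[Si](C)(C)C(C)(C)C)CC[C@@]2(C)[C@@H]1/C=C/B1OC(C)(C)C(C)(C)O1 | intermediate
22 | 3-bromofuran-2(5H)-one | BrC1=CCOC1=O | starting material
23 | 3-O-TBS-14-deoxy-11,12-didehydroandrographolide (free 19-OH, 11E) | C=C1CC[C@@H]2[C@](C)(CO)[C@H](O[Si](C)(C)C(C)(C)C)CC[C@@]2(C)[C@@H]1/C=C/C1=CCOC1=O | intermediate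
24 | 19-O-acetyl-3-O-TBS-14-deoxy-11,12-didehydroandrographolide | C=C1CC[C@@H]2[C@](C)(COC(C)=O)[C@H](O[Si](C)(C)C(C)(C)C)CC[C@@]2(C)[C@@H]1/C=C/C1=CCOC1=O | intermediate
25 | 19-O-acetyl-14-deoxy-11,12-didehydroandrographolide (3R,4R,5S,9R,10R; 11E) | C=C1CC[C@@H]2[C@](C)(COC(C)=O)[C@H](O)CC[C@@]2(C)[C@@H]1/C=C/C1=CCOC1=O | target

**Step count and risks**
Total step count: 18. Longest linear sequence: 18 steps (1 → 25).

Steps most likely to fail:

Step 11. The crowded first conjugate addition may stall, the facial selectivity at C10 may be poor, or proton shuffling may move the exocyclic double bond into conjugation before the quench. The fallback sets out from 14 and makes the two bonds one after the other by known reactions. K2CO3 in MeOH removes the alkynyl silyl group, and catalytic Cs2CO3 in MeOH/THF should stop the intramolecular Michael addition after ring A by protonation in the protic medium. This gives the monocyclic α-ethynyl keto ester F1 (C9 epimers). Soft enolization of the methyl ketone (TBSOTf, Et3N, CH2Cl2) gives the less substituted silyl enol ether F2. The cationic gold catalyst [(JohnPhos)Au(NCMe)]SbF6 in CH2Cl2/MeOH then closes ring B by a Conia-ene-type 6-exo-dig carbocyclization onto the terminal alkyne. Brief base equilibration at C9 to the equatorial ester returns the route to 17.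

Step 12. Condensation at the hindered C6 carbonyl may be slow, and the exocyclic double bond may migrate into conjugation with the new C=N bond, after which hydride reduction would relocate the alkene. The fallback sets out from 17 and removes the oxygen by a radical route. NaBH4/CeCl3 in MeOH at −40 °C reduces the ketone from the open β face to the 6α-alcohol F3. Thiocarbonyl diimidazole with DMAP in toluene at 80 °C gives the imidazolyl thiocarbonate F4. Bu3SnH/AIBN in toluene at 100 °C (Barton–McCombie deoxygenation) gives the C6-methylene diester F5. LiAlH4 then reduces both esters of F5 and the route comes back at 19.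

Step 14. Chemoselectivity between the two primary alcohols may be incomplete, with over-oxidation at C19. The fallback sets out from 19 and differentiates the alcohols by acylation. Ac2O/pyridine/DMAP gives the diacetate F6. K2CO3 in MeOH at 0 °C cleaves the unhindered C11 acetate and leaves the neopentyl, axial C19 acetate, giving the C11 alcohol F7. Dess–Martin periodinane gives the aldehyde F8, which already carries the C19 acetate. CrCl2/LiI/Cl2CHB(pin) gives the (E)-alkenylboronate F9. Suzuki–Miyaura coupling of F9 with 22 (Pd(dppf)Cl2, K3PO4) brings the route back at 24.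

Further compounds
F1 | step 11 | tert-butyl 2-acetyl-6-[(tert-butyldimethylsilyl)oxy]-3-(1-methoxy-1-oxobut-3-yn-2-yl)-1,3-dimethylcyclohexane-1-carboxylate (ring A configured as in 16; C9 epimers) | CC(=O)[C@@H]1[C@](C)(C(=O)OC(C)(C)C)[C@H](O[Si](C)(C)C(C)(C)C)CC[C@@]1(C)C(C#C)C(=O)OC
F2 | step 11 | silyl enol ether of F1 at the acetyl group (C6=C7, O-TBS) | C=C(O[Si](C)(C)C(C)(C)C)[C@@H]1[C@](C)(C(=O)OC(C)(C)C)[C@H](O[Si](C)(C)C(C)(C)C)CC[C@@]1(C)C(C#C)C(=O)OC
F3 | step 12 | 6α-alcohol of 17 | C=C1C[C@H](O)[C@@H]2[C@](C)(C(=O)OC(C)(C)C)[C@H](O[Si](C)(C)C(C)(C)C)CC[C@@]2(C)[C@@H]1C(=O)OC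
F4 | step 12 | O-(imidazol-1-ylthiocarbonyl) derivative of F3 | C=C1C[C@H](OC(=S)n2ccnc2)[C@@H]3[C@](C)(C(=O)OC(C)(C)C)[C@H](O[Si](C)(C)C(C)(C)C)CC[C@@]3(C)[C@@H]1C(=O)OC
F5 | step 12 | C6-methylene diester (17 without the C6 oxygen) | C=C1CC[C@@H]2[C@](C)(C(=O)OC(C)(C)C)[C@H](O[Si](C)(C)C(C)(C)C)CC[C@@]2(C)[C@@H]1C(=O)OC
F6 | step 14 | 11,19-diacetate of 19 | C=C1CC[C@@H]2[C@](C)(COC(C)=O)[C@H](O[Si](C)(C)C(C)(C)C)CC[C@@]2(C)[C@@H]1COC(C)=O
F7 | step 14 | 19-acetate with free C11 alcohol | C=C1CC[C@@H]2[C@](C)(COC(C)=O)[C@H](O[Si](C)(C)C(C)(C)C)CC[C@@]2(C)[C@@H]1CO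
F8 | step 14 | 19-acetate C11 aldehyde | C=C1CC[C@@H]2[C@](C)(COC(C)=O)[C@H](O[Si](C)(C)C(C)(C)C)CC[C@@]2(C)[C@@H]1C=O
F9 | step 14 | 19-acetate (E)-alkenyl pinacol boronate | C=C1CC[C@@H]2[C@](C)(COC(C)=O)[C@H](O[Si](C)(C)C(C)(C)C)CC[C@@]2(C)[C@@H]1/C=C/B1OC(C)(C)C(C)(C)O1
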